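**Retrosynthetic overview**
- The strategy rests on ring A: its ether carbon (oxygen to ring D), the adjacent carbon carrying the two-carbon bridge to ring B, and the free hydroxyl para to the ether oxygen. This pattern is the ring-opened [4+2] adduct of a 2-aryloxyfuran (furan C2–C5 and the furan oxygen) with a terminal ynone (its two alkyne carbons).
- Target 17 comes from macrocyclic keto phenol 15 by C=O to CH2 reduction and O-demethylation. 15 is disconnected at two ring A C–C bonds (furan C2–acyl-bearing alkyne carbon, furan C5–alkyne CH) to the open-chain furan–ynone 13.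
- 13 comes from Weinreb amide 12 and ethynylmagnesium bromide. The aryloxyfuran comes from ring D phenol 8 by nitro displacement on methyl 5-nitro-2-furoate, saponification and protodecarboxylation.
- 8 comes from a Wittig/hydrogenation C–D bridge. The ring B–O–ring C ether comes from an Ullmann coupling of isovanillin with a 4-bromophenyl Weinreb acetamide.
- Rings B, C and D are bought; ring A and the 18-membered ring are formed last, together, in one step.

Key step: step 10

Remark: stilbene 7 is carried as an E/Z mixture because both isomers converge on 8; adduct 14 is a racemic transient whose two bridgehead centres vanish on aromatisation, so the target has no stereocentre to control.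

Step 1
Reactants: 1 4-bromophenylacetyl chloride
Product: 2 2-(4-bromophenyl)-N-methoxy-N-methylacetamide
Conditions: MeNHOMe·HCl, pyridine, CH2Cl2, 0 °C to rt
Reagents that add atoms: N,O-dimethylhydroxylamine hydrochloride, CNOC.Cl
Why: N-acylation of the hydroxylamine by the acid chloride (Weinreb amide formation) puts the later ynone carbon in place in a form that should survive every step up to step 9.

Step 2
Reactants: 2 2-(4-bromophenyl)-N-methoxy-N-methylacetamide; 3 isovanillin (3-hydroxy-4-methoxybenzaldehyde)
Product: 4 2-[4-(5-formyl-2-methoxyphenoxy)phenyl]-N-methoxy-N-methylacetamide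
Conditions: CuI (10 mol%), N,N-dimethylglycine·HCl (30 mol%), Cs2CO3, dioxane, 90 °C
Reagents that add atoms: none
Why: Ligand-accelerated Ullmann diaryl ether coupling of the guaiacol-type phenol with the aryl bromide forms the ring B–O–ring C ether; carbonate is too weak a base to condense the arylacetamide methylene with the aldehyde.

Step 3
Reactants: 5 3-(benzyloxy)benzyl bromide
Product: 6 [3-(benzyloxy)benzyl]triphenylphosphonium bromide
Conditions: PPh3, PhMe, reflux
Reagents that add atoms: triphenylphosphine, c1ccc(cc1)P(c1ccccc1)c1ccccc1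
Why: SN2 quaternisation of triphenylphosphine by the benzylic bromide should give the crystalline Wittig salt.

Step 4
Reactants: 4 2-[4-(5-formyl-2-methoxyphenoxy)phenyl]-N-methoxy-N-methylacetamide; 6 [3-(benzyloxy)benzyl]triphenylphosphonium bromide
Product: 7 2-[4-(5-{2-[3-(benzyloxy)phenyl]ethenyl}-2-methoxyphenoxy)phenyl]-N-methoxy-N-methylacetamide (E/Z mixture)
Conditions: K2CO3, 18-crown-6 (cat.), CH2Cl2, reflux
Reagents that add atoms: none
Why: Wittig olefination with the semistabilised benzylic ylide under mild solid–liquid conditions joins rings C and D without touching the Weinreb amide; the alkene geometry is irrelevant because the next step saturates it.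

Step 5
Reactants: 7 stilbene (E/Z mixture)
Product: 8 2-(4-{5-[2-(3-hydroxyphenyl)ethyl]-2-methoxyphenoxy}phenyl)-N-methoxy-N-methylacetamide
Conditions: H2 (1 atm), 10% Pd/C, EtOAc/MeOH, rt
Reagents that add atoms: none
Why: Catalytic hydrogenation saturates the stilbene and hydrogenolyses the benzyl ether in one operation, freeing only the ring D phenol; the amide N–O bond and the diaryl ether are expected to be inert under these conditions.

Step 6
Reactants: 8 ring D phenol; 9 methyl 5-nitro-2-furoate
Product: 10 methyl 5-{3-[2-(4-methoxy-3-{4-[2-(methoxy(methyl)amino)-2-oxoethyl]phenoxy}phenyl)ethyl]phenoxy}furan-2-carboxylate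
Conditions: K2CO3, DMF, 60 °C
Reagents that add atoms: none
Why: Nucleophilic aromatic substitution (addition–elimination) of the phenoxide at furan C5, activated by the ester, with nitrite as leaving group, gives the 5-aryloxy-2-furoate.

Step 7
Reactants: 10 methyl 5-aryloxy-2-furoate
Product: 11 5-{3-[2-(4-methoxy-3-{4-[2-(methoxy(methyl)amino)-2-oxoethyl]phenoxy}phenyl)ethyl]phenoxy}furan-2-carboxylic acid
Conditions: LiOH·H2O, THF/H2O, rt; then 1 M HCl to pH 3, 0 °C
Reagents that add atoms: lithium hydroxide, [Li+].[OH-]
Why: Saponification of the methyl ester is fast at room temperature, where the Weinreb amide is not hydrolysed.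

Step 8
Reactants: 11 5-aryloxyfuran-2-carboxylic acid
Product: 12 2-[4-(5-{2-[3-(furan-2-yloxy)phenyl]ethyl}-2-methoxyphenoxy)phenyl]-N-methoxy-N-methylacetamide
Conditions: Ag2CO3 (10 mol%), AcOH (5 mol%), DMSO, 120 °C
Reagents that add atoms: none
Why: Silver-catalysed protodecarboxylation of a heteroaryl 2-carboxylic acid, eased by the 5-aryloxy donor, leaves the 2-aryloxyfuran; the amide is a spectator.

Step 9
Reactants: 12 2-aryloxyfuran Weinreb amide
Product: 13 1-[4-(5-{2-[3-(furan-2-yloxy)phenyl]ethyl}-2-methoxyphenoxy)phenyl]but-3-yn-2-one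
Conditions: HC≡CMgBr (excess), THF, −20 to 0 °C; inverse quench into cold aq. NaHSO4/Et2O
Reagents that add atoms: ethynylmagnesium bromide, C#C[Mg]Br
Why: Weinreb ketone synthesis: the magnesium chelate of the tetrahedral adduct prevents over-addition, and the cold acidic inverse quench protonates the released N,O-dimethylhydroxylamine before it can add to the terminal ynone.

Step 10
Reactants: 13 furan–ynone precursor
Product: 15 macrocyclic ring A phenol ketone, via oxa-bridged cycloadduct 14 (not isolated)
Conditions: PhMe (1 mM, syringe-pump addition), 100 °C; then PPTS (cat.), rt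
Reagents that add atoms: none
Why: Proposed new method: the 2-aryloxyfuran is an oxygen-activated diene with its largest HOMO coefficient at C5 and the terminal ynone is a LUMO-lowered dienophile polarised toward its CH terminus, so a normal-demand, asynchronous [4+2] should bond furan C5 to the alkyne CH carbon and furan C2 to the acyl-bearing carbon to give the 7-oxanorbornadiene 14; heterolysis of the bridge C–O bond at the aryloxy-bearing bridgehead (oxocarbenium-stabilised cation) and loss of the proton from the other bridgehead then aromatise it to the 4-aryloxyphenol 15. The closest known reaction types are the intermolecular Diels–Alder/ring-opening of 2-alkoxyfurans with acetylenic esters or ketones to 4-alkoxyphenols and intramolecular furan Diels–Alder reactions; new here is their use on a 2-aryloxyfuran to close a macrocycle. Ring A closes by the cycloaddition itself (furan C2–C5 plus the two alkyne carbons), and the 18-membered ring closes in the same event as a macrocyclising cycloaddition, because the tether runs from the oxygen on furan C2 to the ynone carbonyl. No stereocentre is created in 15, since the two bridgehead centres of racemic 14 are lost on aromatisation. The step needs the acyl carbon ortho to the aryloxy carbon, which the donor–acceptor polarity match secures (the reverse orientation is mismatched and would need a 19-membered meta-bridged ring), and cyclisation over oligomerisation, which the 1 mM pseudo-dilution secures; PPTS only completes the opening of any 14 that persists.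

Step 11
Reactants: 15 macrocyclic ring A phenol ketone
Product: 16 macrocyclic ring A phenol with ring C methyl ether (bridge CH2CH2)
Conditions: Et3SiH, TFA, 0 to 50 °C
Reagents that add atoms: none
Why: Ionic hydrogenation (Kursanov–Parnes) of the aryl ketone to the methylene proceeds through a benzylic cation stabilised by the ortho aryloxy oxygen; phenol, diaryl ethers and the methyl ether tolerate TFA.

Step 12
Reactants: 16 macrocyclic ring A phenol with ring C methyl ether
Product: 17 target CNP0135015.0
Conditions: BBr3 (excess), CH2Cl2, −78 °C to rt; then H2O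
Reagents that add atoms: none
Why: Lewis acid-mediated cleavage of the aryl methyl ether by BBr3 frees the ring C hydroxyl; diaryl ethers are not cleaved under these conditions.

**Compound list**
1 | 4-bromophenylacetyl chloride | O=C(Cl)Cc1ccc(Br)cc1 | starting material
2 | 2-(4-bromophenyl)-N-methoxy-N-methylacetamide | CON(C)C(=O)Cc1ccc(Br)cc1 | intermediate
3 | isovanillin (3-hydroxy-4-methoxybenzaldehyde) | COc1ccc(C=O)cc1O | starting material
4 | 2-[4-(5-formyl-2-methoxyphenoxy)phenyl]-N-methoxy-N-methylacetamide | CON(C)C(=O)Cc1ccc(cc1)Oc1cc(C=O)ccc1OC | intermediate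
5 | 3-(benzyloxy)benzyl bromide | BrCc1cccc(OCc2ccccc2)c1 | starting material
6 | [3-(benzyloxy)benzyl]triphenylphosphonium bromide | [Br-].c1ccc(cc1)COc1cccc(C[P+](c2ccccc2)(c2ccccc2)c2ccccc2)c1 | intermediate
7 | 2-[4-(5-{2-[3-(benzyloxy)phenyl]ethenyl}-2-methoxyphenoxy)phenyl]-N-methoxy-N-methylacetamide, E/Z mixture | CON(C)C(=O)Cc1ccc(cc1)Oc1cc(C=Cc2cccc(OCc3ccccc3)c2)ccc1OC | intermediate
8 | 2-(4-{5-[2-(3-hydroxyphenyl)ethyl]-2-methoxyphenoxy}phenyl)-N-methoxy-N-methylacetamide | CON(C)C(=O)Cc1ccc(cc1)Oc1cc(CCc2cccc(O)c2)ccc1OC | intermediate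
9 | methyl 5-nitro-2-furoate | COC(=O)c1ccc(o1)[N+](=O)[O-] | starting material
10 | methyl 5-{3-[2-(4-methoxy-3-{4-[2-(methoxy(methyl)amino)-2-oxoethyl]phenoxy}phenyl)ethyl]phenoxy}furan-2-carboxylate | CON(C)C(=O)Cc1ccc(cc1)Oc1cc(CCc2cccc(Oc3ccc(o3)C(=O)OC)c2)ccc1OC | intermediate
11 | 5-{3-[2-(4-methoxy-3-{4-[2-(methoxy(methyl)amino)-2-oxoethyl]phenoxy}phenyl)ethyl]phenoxy}furan-2-carboxylic acid | CON(C)C(=O)Cc1ccc(cc1)Oc1cc(CCc2cccc(Oc3ccc(o3)C(O)=O)c2)ccc1OC | intermediate
12 | 2-[4-(5-{2-[3-(furan-2-yloxy)phenyl]ethyl}-2-methoxyphenoxy)phenyl]-N-methoxy-N-methylacetamide | CON(C)C(=O)Cc1ccc(cc1)Oc1cc(CCc2cccc(Oc3ccco3)c2)ccc1OC | intermediate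
13 | 1-[4-(5-{2-[3-(furan-2-yloxy)phenyl]ethyl}-2-methoxyphenoxy)phenyl]but-3-yn-2-one | C#CC(=O)Cc1ccc(cc1)Oc1cc(CCc2cccc(Oc3ccco3)c2)ccc1OC | intermediate
14 | oxa-bridged macrocyclic cycloadduct (7-oxabicyclo[2.2.1]hepta-2,5-diene with the aryloxy group on one bridgehead and the acyl group on the adjacent alkene carbon), racemic | COc1ccc2cc1Oc1ccc(cc1)CC(=O)C1=CC3C=CC1(O3)Oc1cccc(c1)CC2 | intermediate
15 | macrocyclic ketone: ring A hydroxyl free, ring C methyl ether, C=O on the bridge carbon next to ring A | Oc1ccc2c(c1)C(=O)Cc1ccc(cc1)Oc1cc(ccc1OC)CCc1cccc(c1)O2 | intermediate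
16 | macrocycle with ring A hydroxyl free and ring C methyl ether | Oc1ccc2c(c1)CCc1ccc(cc1)Oc1cc(ccc1OC)CCc1cccc(c1)O2 | intermediate
17 | CNP0135015.0 | Oc1ccc2c(c1)CCc1ccc(cc1)Oc1cc(ccc1O)CCc1cccc(c1)O2 | target

**Step count**
Total: 12 steps. Longest linear sequence: 11 steps (1 → 2 → 4 → 7 → 8 → 10 → 11 → 12 → 13 → 15 → 16 → 17).

**Steps most likely to fail**

Step 10. Intermolecular cycloaddition or conjugate addition may outrun ring closure and give oligomers, or the adduct may revert or the aryloxyfuran hydrolyse before aromatisation. The fallback uses known chemistry and builds ring A from a preformed arene, closing the macrocycle at the ring D–O–ring A ether. It sets out from 8. The phenol is deprotonated, and the aryl Grignard reagent from 4-(benzyloxy)-2-bromo-1-fluorobenzene (iPrMgCl·LiCl, THF, −15 °C) is added to the Weinreb amide to give the open-chain fluoroaryl ketone 1-[5-(benzyloxy)-2-fluorophenyl]-2-(4-{5-[2-(3-hydroxyphenyl)ethyl]-2-methoxyphenoxy}phenyl)ethan-1-one F1. Intramolecular nucleophilic aromatic substitution of the ring D phenoxide at the fluorine-bearing carbon ortho to the ketone (Cs2CO3, DMSO, high dilution, 110 °C) should then give the macrocyclic benzyl ether of the keto phenol F2. Hydrogenolysis (H2, Pd/C, EtOAc, rt) removes the benzyl group and comes back to the route at 15; over-reduction of the ketone would give 16, which is also on the route.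

Step 9. The released N,O-dimethylhydroxylamine may add to the new ynone during the quench, the Grignard reagent may enolise the arylacetamide, or the acidic quench may open the aryloxyfuran. The fallback sets out from 12 and avoids releasing an amine next to the ynone. DIBAL-H (THF, −78 °C) should give the arylacetaldehyde 2-[4-(5-{2-[3-(furan-2-yloxy)phenyl]ethyl}-2-methoxyphenoxy)phenyl]acetaldehyde F3. Addition of ethynylmagnesium bromide (THF, −78 to 0 °C, neutral NH4Cl quench) gives the racemic propargylic alcohol 1-[4-(5-{2-[3-(furan-2-yloxy)phenyl]ethyl}-2-methoxyphenoxy)phenyl]but-3-yn-2-ol F4. Oxidation with Dess–Martin periodinane (NaHCO3, CH2Cl2, 0 °C) comes back to the route at 13.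

Step 8. Protodecarboxylation may stall, or heat and acid may degrade the electron-rich aryloxyfuran as it forms. The fallback sets out from 8 and replaces decarboxylation by decarbonylation. Nitro displacement on 5-nitrofuran-2-carbaldehyde (K2CO3, DMF, rt to 50 °C) should give the aryloxyfurfural 2-[4-(5-{2-[3-(5-formylfuran-2-yloxy)phenyl]ethyl}-2-methoxyphenoxy)phenyl]-N-methoxy-N-methylacetamide F5. Catalytic decarbonylation ([RhCl(cod)]2 with 1,3-bis(diphenylphosphino)propane, diglyme, reflux) then comes back to the route at 12.

Further compounds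
F1 | step 10 | 1-[5-(benzyloxy)-2-fluorophenyl]-2-(4-{5-[2-(3-hydroxyphenyl)ethyl]-2-methoxyphenoxy}phenyl)ethan-1-one | O=C(Cc1ccc(cc1)Oc1cc(CCc2cccc(O)c2)ccc1OC)c1cc(OCc2ccccc2)ccc1F
F2 | step 10 | macrocyclic ketone with ring A benzyl ether and ring C methyl ether (benzyl ether of 15) | O=C1Cc2ccc(cc2)Oc2cc(ccc2OC)CCc2cccc(c2)Oc2ccc(OCc3ccccc3)cc12
F3 | step 9 | 2-[4-(5-{2-[3-(furan-2-yloxy)phenyl]ethyl}-2-methoxyphenoxy)phenyl]acetaldehyde | O=CCc1ccc(cc1)Oc1cc(CCc2cccc(Oc3ccco3)c2)ccc1OC
F4 | step 9 | 1-[4-(5-{2-[3-(furan-2-yloxy)phenyl]ethyl}-2-methoxyphenoxy)phenyl]but-3-yn-2-ol, racemic | C#CC(O)Cc1ccc(cc1)Oc1cc(CCc2cccc(Oc3ccco3)c2)ccc1OC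
F5 | step 8 | 2-[4-(5-{2-[3-(5-formylfuran-2-yloxy)phenyl]ethyl}-2-methoxyphenoxy)phenyl]-N-methoxy-N-methylacetamide | CON(C)C(=O)Cc1ccc(cc1)Oc1cc(CCc2cccc(Oc3ccc(C=O)o3)c2)ccc1OC
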